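**Assumptions**

- The target is drawn as the free bis(hydrogen sulfate). It is delivered in that protonation state by cold acidification of its potassium salt; the salt is the form in which it should be stored.
- Compound 1 is taken to be a purchasable catalogue compound.
- Atom labels C1–C6, O3, O4 and O5 always mean positions of the target ring (C1 bears the CH2O group). Plain numbers mean compounds.

## Analysis of the target

The target 14 is one benzene ring with five substituents and no stereocentre. C1 carries CH2OSO3H, C2 and C3 carry bromine, C4 carries the aryl O-sulfate, C5 a free phenol and C6 the only ring hydrogen. The substituents form one unbroken arc from C1 to C5, so every bond must be made between two occupied positions. O4 and O5 differ only in their neighbours (Br on C3, H on C6), yet one must end as a sulfate and the other as a free phenol. The aryl sulfate is labile to acid. The benzylic sulfate sits para to O4, so any intermediate with a free O4 phenoxide and a benzylic leaving group can lose it through a para-quinone methide. The C–Br bonds rule out hydrogenolysis and organolithium chemistry once they are in place. The feature the route is built on is the vicinal pair C2–Br/C3–Br: two identical atoms on neighbouring carbons are what an aryne leaves behind when it adds a halogen molecule. C3, C4 and C5 form the 3,4,5-oxygenation pattern of the gallic series if C3 is first carried as an oxygen-bearing carbon. The difficulty is therefore selectivity, not size: placing both bromines with certainty, keeping O4 and O5 distinct, and introducing the sulfates last.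

## Retrosynthetic reasoning

**14 back to 11.** Both O–SO3 bonds are cut and O5 is returned to its triflate, giving diol 11. A triflate is chosen for O5 because an acyl group would migrate to the neighbouring O4 through a tetrahedral intermediate, whereas sulfonyl transfer needs an in-line geometry that a five-membered transition state cannot reach. The forward reaction sulfates the alcohol and the phenol, then cleaves the triflate with hydroxide, which sulfate monoester anions tolerate.

**11 back to 10 and 9.** The hydroxymethyl group of 11 is returned to the aldehyde of 10. 10 is then traced to 9 by restoring the O4–CH3 bond and the dioxolane. O4 is the only methylated oxygen from the first compound onward, so telling O4 from O5 is never a selectivity problem.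

**9 back to 7 through 8 (key disconnection).** Both C–Br bonds are cut at once. This leads to aryne 8, with its triple bond between C2 and C3, and to bromine. The cut is made here because both termini receive the same atom, so the unsymmetrical aryne raises no regiochemical question. Its precursor 7 carries silicon on C2, a triflate on C3 and a second triflate on C5. The gain is that the bromines enter after the oxygens are differentiated, at positions fixed by silicon and triflate and not by directing effects. The price is that C3 must be carried as an oxygen-bearing carbon and C2 as a silicon-bearing one.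

**7 back to 6.** Two O–S bonds are cut, giving diphenol 6. One triflation serves three purposes: the triflate next to silicon becomes the leaving group, the other masks O5, and together they make the ring too electron-poor for bromine to attack.

**6 back to 3 through 4 and 5.** The C2–Si bond is cut. It is formed by moving silicon from O3 to a lithiated C2, so the precursor is bromide 3. The single bromine of 3 decides which of two formerly equivalent oxygens becomes the leaving group.

**3 back to 2 and 1.** The dioxolane is opened to aldehyde 2, and the C2–Br bond of 2 is cut to give the symmetrical aldehyde 1, in which C2 and C6 are equivalent. This bromine is a placeholder for silicon; bromine returns to C2 in the key step.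

## Alternatives that were turned down

**Alternative 1:** The textbook disconnection cuts C3–Br and C2–Br one after the other. The forward key step is two electrophilic brominations of vanillin A1, first ortho to the O4 hydroxyl and then para to the O5 methoxy group, giving A2. The O5 methyl ether of A2 cannot be removed once sulfates are present. It would have to be cleaved to catechol A3, whose O4 and O5 must then be told apart by acidity alone before sulfation, followed by a protection and deprotection pair. In step count it is no worse than the chosen route. It was turned down because its selectivity rests on that one acidity difference, and because it is the route drawn first and builds nothing the substrate does not dictate.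

**Alternative 2:** The ring is cut at C2–C3 and C1–C6. The forward key step is a Diels–Alder reaction of diene A4 with bromoalkyne A5 to cycloadduct A6, followed by dehydrogenation to A7. The two oxygen substituents of A4 cancel each other as directing groups, and the required orientation brings the two bromine-bearing carbons together, so the regiochemistry is not secured. A6 can also aromatise by losing HBr, which destroys one of the two C–Br bonds the reaction was meant to deliver. A7 would still carry an undifferentiated catechol.

**Alternative 3:** The ring is made from another ring, cutting C3–C4 and C5–C6. The forward key step is a Diels–Alder reaction of 2-pyrone A8 with vinylene carbonate A9, then loss of CO2 and dehydrogenation to catechol carbonate A10. A8 already contains the vicinal dibromide, on a ring that is harder to make than the target. An electron-poor dibromopyrone and a sluggish dienophile need forcing temperatures, and the intermediate can aromatise by losing a carbonate oxygen instead of hydrogen. The cyclic carbonate again leaves O4 and O5 undifferentiated.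

Key step: step 5

## Route

Step 1
Reactants: 1 3,5-dihydroxy-4-methoxybenzaldehyde
Product: 2 2-bromo-3,5-dihydroxy-4-methoxybenzaldehyde
Conditions: NBS (1.0 equiv), MeCN, −20 to 0 °C
Reagents that add atoms: N-bromosuccinimide, O=C1CCC(=O)N1Br
Why: Electrophilic aromatic bromination; C2 and C6 of 1 are equivalent and each lies ortho to one hydroxyl and para to the other, so one equivalent should give a single monobromide, with the formyl group and the first bromine slowing a second substitution.

Step 2
Reactants: 2 2-bromo-3,5-dihydroxy-4-methoxybenzaldehyde
Product: 3 4-bromo-5-(1,3-dioxolan-2-yl)-2-methoxybenzene-1,3-diol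
Conditions: ethylene glycol, TsOH (cat.), toluene, reflux, Dean–Stark trap
Reagents that add atoms: ethylene glycol, OCCO
Why: Acid-catalysed acetalisation with azeotropic removal of water; the dioxolane masks the formyl group against n-BuLi in step 3 and should survive bromine–lithium exchange at −78 °C.

Step 3
Reactants: 3 4-bromo-5-(1,3-dioxolan-2-yl)-2-methoxybenzene-1,3-diol
Product: 6 5-(1,3-dioxolan-2-yl)-2-methoxy-4-(trimethylsilyl)benzene-1,3-diol, via bis(trimethylsilyl) ether 4 (not isolated), via lithium phenolate 5 (not isolated)
Conditions: HMDS, THF, 65 °C, then evaporation; n-BuLi (1.1 equiv), THF, −78 to 0 °C; MeOH; aq NH4Cl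
Reagents that add atoms: hexamethyldisilazane, C[Si](C)(C)N[Si](C)(C)C
Why: O-Silylation, bromine–lithium exchange and retro-Brook rearrangement (1,3 shift of silicon from oxygen to carbon); only the silyl group on the oxygen next to the lithiated carbon can migrate, which places silicon on C2, and the methanol quench removes the remaining O-silyl group.

Step 4
Reactants: 6 5-(1,3-dioxolan-2-yl)-2-methoxy-4-(trimethylsilyl)benzene-1,3-diol
Product: 7 5-(1,3-dioxolan-2-yl)-2-methoxy-4-(trimethylsilyl)-1,3-phenylene bis(trifluoromethanesulfonate)
Conditions: Tf2O (2.5 equiv), pyridine, CH2Cl2, 0 °C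
Reagents that add atoms: trifluoromethanesulfonic anhydride, O=S(=O)(OS(=O)(=O)C(F)(F)F)C(F)(F)F
Why: O-Sulfonylation of both phenols; the triflate ortho to silicon becomes the leaving group of the aryne precursor, and the other masks O5 and helps deactivate the ring.

Step 5
Reactants: 7 5-(1,3-dioxolan-2-yl)-2-methoxy-4-(trimethylsilyl)-1,3-phenylene bis(trifluoromethanesulfonate)
Product: 9 3,4-dibromo-5-(1,3-dioxolan-2-yl)-2-methoxyphenyl trifluoromethanesulfonate, via aryne 8 (not isolated)
Conditions: CsF (3 equiv), Br2 (2 equiv), MeCN, 0 °C to rt, dark
Reagents that add atoms: bromine, BrBr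
Why: Fluoride attacks silicon on C2 and the developing aryl anion expels the triflate on C3, the only leaving group ortho to silicon, to give aryne 8 with its triple bond between C2 and C3; the triflate on C5 has no ortho silicon and stays. Bromine then adds across the strained bond, so both C–Br bonds of the target form in one operation. The closest known reaction type is the addition of elemental halogens to arynes, generated thermally or from ortho-silylaryl triflates with fluoride, to give 1,2-dihaloarenes. No ring is closed and no stereocentre is formed. Regioselectivity is not needed: 8 is unsymmetrical, flanked by the acetal-bearing C1 and the methoxy-bearing C4, but both termini receive the same atom. What is needed is chemoselectivity of bromine for 8 over 7 and 9, and the substrate secures it: the ring carries two triflates and its methoxy group is twisted out of conjugation between two ortho substituents, so the C6–H and C2–Si bonds are poor sites for electrophilic attack. Bromine can therefore be present in excess from the start, which should let it outrun fluoride and acetonitrile as partners for 8.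

Step 6
Reactants: 9 3,4-dibromo-5-(1,3-dioxolan-2-yl)-2-methoxyphenyl trifluoromethanesulfonate
Product: 10 3,4-dibromo-5-formyl-2-hydroxyphenyl trifluoromethanesulfonate
Conditions: BBr3 (4 equiv), CH2Cl2, −78 to 0 °C; then H2O, THF, rt
Reagents that add atoms: none
Why: Lewis-acid ether cleavage; BBr3 should demethylate the one aryl methyl ether (O4) and open the dioxolane, which gives the aldehyde on aqueous work-up, while the aryl triflate and aryl bromides are inert to it.

Step 7
Reactants: 10 3,4-dibromo-5-formyl-2-hydroxyphenyl trifluoromethanesulfonate
Product: 11 3,4-dibromo-2-hydroxy-5-(hydroxymethyl)phenyl trifluoromethanesulfonate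
Conditions: NaBH4, THF/EtOH, 0 °C; aqueous work-up at pH 4
Reagents that add atoms: none
Why: Hydride reduction of the aldehyde; aryl triflate and aryl bromides should not react with NaBH4 at 0 °C, and the work-up avoids acidic alcohol because 11 is a para-hydroxybenzyl alcohol.

Step 8
Reactants: 11 3,4-dibromo-2-hydroxy-5-(hydroxymethyl)phenyl trifluoromethanesulfonate
Product: 14 [2,3-dibromo-6-hydroxy-4-(sulfooxymethyl)phenyl] hydrogen sulfate, via bis(pyridinium) disulfate 12 (not isolated), via tripotassium salt 13 (not isolated)
Conditions: SO3·pyridine (6 equiv), pyridine, 0 °C to rt; 2 M aq KOH, 1,4-dioxane, rt; 1 M HCl to pH 1, 0 °C; C18 chromatography (H2O/MeCN)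
Reagents that add atoms: sulfur trioxide–pyridine complex, [O-]S(=O)(=O)[n+]1ccccc1
Why: O-Sulfation of the alcohol and the phenol, then cleavage of the aryl triflate by hydroxide, then protonation; sulfate monoester anions resist hydroxide and should not migrate between the catechol oxygens. The O4 phenoxide of 11 is weakly basic (ortho bromine, ortho triflate), which should keep para-quinone methide formation from the intermediate benzylic monosulfate slow.

## Compound list

1 | 3,5-dihydroxy-4-methoxybenzaldehyde | COc1c(O)cc(C=O)cc1O | starting material
2 | 2-bromo-3,5-dihydroxy-4-methoxybenzaldehyde | COc1c(O)cc(C=O)c(Br)c1O | intermediate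
3 | 4-bromo-5-(1,3-dioxolan-2-yl)-2-methoxybenzene-1,3-diol | COc1c(O)cc(C2OCCO2)c(Br)c1O | intermediate
4 | 2-[2-bromo-4-methoxy-3,5-bis(trimethylsilyloxy)phenyl]-1,3-dioxolane | COc1c(O[Si](C)(C)C)cc(C2OCCO2)c(Br)c1O[Si](C)(C)C | intermediate
5 | lithium 3-(1,3-dioxolan-2-yl)-6-methoxy-2-(trimethylsilyl)-5-(trimethylsilyloxy)phenolate | [Li+].COc1c(O[Si](C)(C)C)cc(C2OCCO2)c([Si](C)(C)C)c1[O-] | intermediate
6 | 5-(1,3-dioxolan-2-yl)-2-methoxy-4-(trimethylsilyl)benzene-1,3-diol | COc1c(O)cc(C2OCCO2)c([Si](C)(C)C)c1O | intermediate
7 | 5-(1,3-dioxolan-2-yl)-2-methoxy-4-(trimethylsilyl)-1,3-phenylene bis(trifluoromethanesulfonate) | COc1c(OS(=O)(=O)C(F)(F)F)cc(C2OCCO2)c([Si](C)(C)C)c1OS(=O)(=O)C(F)(F)F | intermediate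
8 | 5-(1,3-dioxolan-2-yl)-2-methoxy-3,4-didehydrophenyl trifluoromethanesulfonate (aryne) | COC1=C(OS(=O)(=O)C(F)(F)F)C=C(C2OCCO2)C#C1 | intermediate
9 | 3,4-dibromo-5-(1,3-dioxolan-2-yl)-2-methoxyphenyl trifluoromethanesulfonate | COc1c(OS(=O)(=O)C(F)(F)F)cc(C2OCCO2)c(Br)c1Br | intermediate
10 | 3,4-dibromo-5-formyl-2-hydroxyphenyl trifluoromethanesulfonate | O=Cc1cc(OS(=O)(=O)C(F)(F)F)c(O)c(Br)c1Br | intermediate
11 | 3,4-dibromo-2-hydroxy-5-(hydroxymethyl)phenyl trifluoromethanesulfonate | OCc1cc(OS(=O)(=O)C(F)(F)F)c(O)c(Br)c1Br | intermediate
12 | bis(pyridinium) 2,3-dibromo-4-(sulfonatooxymethyl)-6-(trifluoromethanesulfonyloxy)phenyl sulfate | [O-]S(=O)(=O)OCc1cc(OS(=O)(=O)C(F)(F)F)c(OS(=O)(=O)[O-])c(Br)c1Br.c1cc[nH+]cc1.c1cc[nH+]cc1 | intermediate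
13 | tripotassium 3,4-dibromo-2-(sulfonatooxy)-5-(sulfonatooxymethyl)phenolate | [K+].[K+].[K+].[O-]S(=O)(=O)OCc1cc([O-])c(OS(=O)(=O)[O-])c(Br)c1Br | intermediate
14 | [2,3-dibromo-6-hydroxy-4-(sulfooxymethyl)phenyl] hydrogen sulfate | O=S(=O)(O)OCc1cc(O)c(OS(=O)(=O)O)c(Br)c1Br | target

## Step count and least certain steps

Total step count: 8. Longest linear sequence: 8 steps (the route is fully linear).

**The key step (step 5).** The aryne may be consumed before bromine reaches it, by addition of fluoride and protonation or by reaction with the solvent. Bromine may also slowly oxidise the acetal C–H bond. The fallback sets out from 7 and comes back at 9. The aryne is generated with KF and 18-crown-6 in THF in the presence of hexamethylditin, Pd(OAc)2 and tert-octyl isocyanide. The divalent palladium salt is reduced in the flask to the zerovalent catalyst, which inserts the aryne into the Sn–Sn bond to give 5-(1,3-dioxolan-2-yl)-2-methoxy-3,4-bis(trimethylstannyl)phenyl trifluoromethanesulfonate F1. Both C–Sn bonds are then replaced by ipso-bromodestannylation with Br2 in CH2Cl2 at −78 °C, giving 9. The bromines then arrive by substitution at carbon–tin bonds and no longer depend on free bromine meeting a free aryne.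

**Step 8.** The benzylic hydroxyl may be sulfated before O4. The resulting para-hydroxybenzyl sulfate can then lose sulfate by 1,6-elimination, and pyridine would capture the quinone methide. Partial hydrolysis of the aryl sulfate during acidification is a second risk. The fallback sets out from 10 and comes back at 13. It sulfates O4 while C1 is still an aldehyde, so no benzylic leaving group exists:
- SO3·pyridine in pyridine, then tributylamine, gives tributylammonium 2,3-dibromo-4-formyl-6-(trifluoromethanesulfonyloxy)phenyl sulfate F2.
- NaBH4 reduces it to tributylammonium 2,3-dibromo-4-(hydroxymethyl)-6-(trifluoromethanesulfonyloxy)phenyl sulfate F3.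
- SO3·pyridine sulfates the alcohol to the tributylammonium pyridinium salt of 2,3-dibromo-4-(sulfonatooxymethyl)-6-(trifluoromethanesulfonyloxy)phenyl sulfate F4.
- Aqueous KOH cleaves the triflate to 13, which is acidified as in the route.

**Step 1.** A second bromination at C6 may compete, because both free positions are activated alike, and would give mixtures. The fallback sets out from 1 and comes back at 6, bypassing steps 1 to 3 by making the C–Si bond through directed ortho-metalation:
- Acetalisation of 1 gives 5-(1,3-dioxolan-2-yl)-2-methoxybenzene-1,3-diol F5.
- Diethylcarbamoyl chloride and base give 5-(1,3-dioxolan-2-yl)-2-methoxy-1,3-phenylene bis(N,N-diethylcarbamate) F6.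
- s-BuLi and TMEDA at −78 °C lithiate one of the two equivalent positions between a carbamate and the dioxolane, and Me3SiCl gives 5-(1,3-dioxolan-2-yl)-2-methoxy-4-(trimethylsilyl)-1,3-phenylene bis(N,N-diethylcarbamate) F7.
- LiAlH4 in THF cleaves both carbamates to 6.

**Step 6.** Demethylation of the hindered, electron-poor ether may stall, or excess BBr3 may convert the liberated formyl group into a benzylidene dibromide. The fallback sets out from 9 and comes back at 10. Aqueous HCl in THF hydrolyses the dioxolane to 3,4-dibromo-5-formyl-2-methoxyphenyl trifluoromethanesulfonate F8. LiCl in DMF at 120 °C then removes the methyl group by nucleophilic attack at the methyl carbon; the para-formyl group and the two ortho substituents make the O4 phenoxide a good leaving group.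

## Further compounds

F1 | step 5 | 5-(1,3-dioxolan-2-yl)-2-methoxy-3,4-bis(trimethylstannyl)phenyl trifluoromethanesulfonate | COc1c(OS(=O)(=O)C(F)(F)F)cc(C2OCCO2)c([Sn](C)(C)C)c1[Sn](C)(C)C
F2 | step 8 | tributylammonium 2,3-dibromo-4-formyl-6-(trifluoromethanesulfonyloxy)phenyl sulfate | O=Cc1cc(OS(=O)(=O)C(F)(F)F)c(OS(=O)(=O)[O-])c(Br)c1Br.CCCC[NH+](CCCC)CCCC
F3 | step 8 | tributylammonium 2,3-dibromo-4-(hydroxymethyl)-6-(trifluoromethanesulfonyloxy)phenyl sulfate | OCc1cc(OS(=O)(=O)C(F)(F)F)c(OS(=O)(=O)[O-])c(Br)c1Br.CCCC[NH+](CCCC)CCCC
F4 | step 8 | tributylammonium pyridinium 2,3-dibromo-4-(sulfonatooxymethyl)-6-(trifluoromethanesulfonyloxy)phenyl sulfate | [O-]S(=O)(=O)OCc1cc(OS(=O)(=O)C(F)(F)F)c(OS(=O)(=O)[O-])c(Br)c1Br.CCCC[NH+](CCCC)CCCC.c1cc[nH+]cc1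
F5 | step 1 | 5-(1,3-dioxolan-2-yl)-2-methoxybenzene-1,3-diol | COc1c(O)cc(C2OCCO2)cc1O
F6 | step 1 | 5-(1,3-dioxolan-2-yl)-2-methoxy-1,3-phenylene bis(N,N-diethylcarbamate) | CCN(CC)C(=O)Oc1cc(C2OCCO2)cc(OC(=O)N(CC)CC)c1OC
F7 | step 1 | 5-(1,3-dioxolan-2-yl)-2-methoxy-4-(trimethylsilyl)-1,3-phenylene bis(N,N-diethylcarbamate) | CCN(CC)C(=O)Oc1cc(C2OCCO2)c([Si](C)(C)C)c(OC(=O)N(CC)CC)c1OC
F8 | step 6 | 3,4-dibromo-5-formyl-2-methoxyphenyl trifluoromethanesulfonate | COc1c(OS(=O)(=O)C(F)(F)F)cc(C=O)c(Br)c1Br
A1 | alternative 1 | vanillin (4-hydroxy-3-methoxybenzaldehyde) | COc1cc(C=O)ccc1O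
A2 | alternative 1 | 2,3-dibromo-4-hydroxy-5-methoxybenzaldehyde | COc1cc(C=O)c(Br)c(Br)c1O
A3 | alternative 1 | 2,3-dibromo-4,5-dihydroxybenzaldehyde | O=Cc1cc(O)c(O)c(Br)c1Br
A4 | alternative 2 | (Z)-1-bromo-2,3-bis(trimethylsilyloxy)buta-1,3-diene | Br/C=C(\O[Si](C)(C)C)C(=C)O[Si](C)(C)C
A5 | alternative 2 | methyl 3-bromopropiolate | COC(=O)C#CBr
A6 | alternative 2 | methyl 2,3-dibromo-4,5-bis(trimethylsilyloxy)cyclohexa-1,4-diene-1-carboxylate (racemic) | COC(=O)C1=C(Br)C(Br)C(O[Si](C)(C)C)=C(O[Si](C)(C)C)C1
A7 | alternative 2 | methyl 2,3-dibromo-4,5-dihydroxybenzoate | COC(=O)c1cc(O)c(O)c(Br)c1Br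
A8 | alternative 3 | 3,4-dibromo-5-(methoxymethyl)-2H-pyran-2-one | COCC1=COC(=O)C(Br)=C1Br
A9 | alternative 3 | vinylene carbonate | O=C1OC=CO1
A10 | alternative 3 | 4,5-dibromo-6-(methoxymethyl)-1,3-benzodioxol-2-one | COCc1cc2OC(=O)Oc2c(Br)c1Br
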